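Atoms carry labdane numbers: ring A = C1–C5 and C10, gem-dimethyl on C4, the chain C6–C7–C8(=O)–CH3 on C5, and CH3 plus the C9 ketone on C10, continuing as C11–C12–C13(CH3)=C14–C15–OAc. Compounds carry the numbers 1–25 of the steps below.

## Analysis of the target

Target 25 is an 8,9-seco-labdane with a single carbocycle, ring A. C4 bears a gem-dimethyl group, C5 a 3-oxobutyl chain, and C10 a methyl group and the C9 ketone, whose chain ends in an (E)-trisubstituted alkene and a primary allylic acetate. The two stereocentres are adjacent: C5 (R, tertiary) and C10 (R, quaternary). The C5 chain is cis to the C10 methyl and trans to C9, as in a trans-decalin whose ring B has been opened between C8 and C9. Neither centre can be corrected later, because C10 has no hydrogen and C5 is not α to a carbonyl. C5 lies between two quaternary carbons (C4 and C10), so every bond to it is made in a crowded environment. The sensitive groups are the allylic acetate (cleaved by nucleophilic base, ionised by acid or zerovalent palladium) and two ketones in a 1,6-relationship, of which only C8 is unhindered. The hard part is the all-carbon quaternary centre C10 on a ring with no resident stereocentre, followed by relay of its configuration to C5. The plan rests on one feature: C10 is α to C9, and while C5 is carried as a ring ketone C10 sits between two carbonyls, with quaternary C4 blocking the other α-position. A single, doubly stabilised enolate at C10 is then open to catalytic asymmetric methylation.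

## Retrosynthetic reasoning

25 ⇒ 24. No skeletal bond is cut; the C8 carbonyl goes back to its dioxolane. C8 is the only unhindered, doubly enolisable carbonyl and must stay masked while enolate and organometallic chemistry is done elsewhere. The forward step has to hydrolyse the ketal without touching the allylic acetate.

24 ⇒ 21 + 22. The C11–C12 bond is cut. C10 is quaternary, so the enolate of 21 can form only at C11, and the partner is allylic bromide 22, which brings the (E)-alkene and the acetate ready-made. Cutting at C9–C10 or C9–C11 would need an acyl anion at a neopentyl carbon or a homoallylic organometallic that is not available. The forward reaction must alkylate once and spare the acetate.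

21 ⇒ 20 ⇒ 19 ⇒ 18. The C9–C11 bond is traced to aldehyde 19 and a methyl nucleophile, and C9 is taken back to the primary alcohol 18. This is longer than a direct ester-to-ketone change, but the C9 hydroxyl of 18 is needed for the next disconnection, and 19 cannot enolise.

18 ⇒ 17. The C5–H bond is traced to hydrogenation of an exocyclic C5=C6 alkene. The C9 hydroxymethyl group is the one substituent on C10 that can hold a metal; hydrogen delivered from its face puts the chain trans to C9, as required. The forward reaction must reach a trisubstituted alkene between two quaternary carbons and obey the hydroxyl.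

17 ⇒ 16 ⇒ 14 ⇒ 13. These are functional-group changes: alcohol from tert-butyl ester, alkene from a C5 tertiary alcohol, saturated C6–C7 from an alkyne. Dehydration has one direction only, since C4 and C10 carry no hydrogen. It precedes ester reduction so that only one hydroxyl is present, and it follows alkyne reduction because the propargylic alcohol has no β-hydrogen at all.

13 ⇒ 8 + 10. The C5–C6 bond is cut, giving ring ketone 8 and the metal acetylide of 10 (11, 12). The carbonyl that activates C10 in the key step now serves as the electrophile, and a rod-shaped sp nucleophile is the only carbon nucleophile slim enough to reach it. Alkyne 10 comes from 9 by ketalisation, so C6–C8 and the methyl arrive in one piece with C8 already masked.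

8 ⇒ 5 + 6. This is the key disconnection, C10–CH3. In 5, C10 is the only acidic position; removing the methyl (and not the C9 or C5 substituent) leaves a simple, quickly made precursor with no fixed stereocentre and the smallest electrophile, 6. The forward reaction must select one face of the enolate.

5 ⇒ 1 + 2. The C9–C10 bond is cut: C-acylation of the only possible enolate of 1.

## Alternatives that were turned down

Alternative 1: [2,3]-Wittig–Still shift to the quaternary carbon.
- **Disconnection:** the C9–C10 bond of A1, which is 18 with an extra C1=C2 alkene.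
- **Forward key step:** tin–lithium exchange on the stannylmethyl ether A2 (C1=C10 alkene, C2 oxygen trans to the C5 chain). The shift forms C9–C10 on the ring face from which the C2–O bond leaves and moves the alkene to C1=C2.
- **For:** the five-membered, intramolecular transition state tolerates a quaternary terminus and transfers the C2 configuration to C10 faithfully. C5 is already in place, so neither the addition to a doubly neopentyl ketone nor the directed hydrogenation of a crowded alkene is needed. On these two points it is the stronger plan.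
- **Against:** A2 already holds two stereocentres. C5, next to the gem-dimethyl group, would need a regio- and enantioselective γ-alkylation of a trimethylcyclohexenone or an equivalent, followed by a trans-selective 1,2-reduction. Stoichiometric tin is used, and a [1,2]-shift can compete when the carbanion must reach a fully substituted alkene carbon beside branched C5. After A1 an extra ring hydrogenation and the same five-step C9 end game remain.
- **Comparison:** the absolute-configuration problem is moved to C5 of A2, not solved. The chosen route sets C10 catalytically two steps from purchased 1 and needs no tin.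

Alternative 2: conjugate addition–aldol union of three fragments.
- **Disconnection:** C5–C6 and C9–C10 together, giving enone A4, Grignard reagent A5 and aldehyde A6.
- **Forward key step:** a chiral copper–ferrocenyl diphosphine catalyst adds A5 to C5 of A4, and aldol capture by A6 at C10 in the same flask gives A3.
- **For:** the whole carbon skeleton and both stereocentres arise in one operation, and the aldehyde should approach anti to the new C5 chain, which is the required trans relationship. In convergence and step count up to this point it is clearly stronger.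
- **Against:** the β-carbon C5 is neopentyl and the enone is α-substituted, a demanding case for catalytic asymmetric conjugate addition. The tetrasubstituted enolate must then form a quaternary centre with an enolisable aldehyde, so proton transfer and retro-aldol are likely. A3 keeps a C1 ketone that the target lacks; it must be deoxygenated next to quaternary C10 in the presence of a ketal, an alkene and an allylic acetate. Oxidising C9 before that gives a 2,2-disubstituted 1,3-diketone prone to retro-Claisen cleavage.
- **Comparison:** the chosen route also uses a temporary ring ketone, but at C5, where it becomes the point of attachment of the chain and leaves nothing to remove.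

Alternative 3: lactone-enolate Claisen ring contraction to ring A.
- **Disconnection:** the C5–C10 bond of acid A7, traced to δ-lactone A8.
- **Forward key step:** A8 is converted into silyl ketene acetal A9, which rearranges on warming. C5–C10 forms, the lactone C–O bond breaks and the cyclohexene closes.
- **For:** the lactone ring enforces a boat transition state, so both stereocentres and their trans relationship come from one pericyclic event. The absolute configuration comes from a single carbinol centre, independent of any catalyst. In stereochemical predictability it is stronger than the chosen route.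
- **Against:** the new bond joins an enolate carbon next to quaternary C4 to a fully substituted alkene terminus through a boat. By the boat geometry, A8 needs a (Z)-trisubstituted alkene and an (S)-carbinol, which takes several steps. After A7 the carboxyl carbon C6 needs a three-carbon homologation at a crowded position, the ring alkene must be reduced and C9 is still to be elaborated.
- **Comparison:** the chosen route buys ring A and spends its steps on the two chains; this alternative would be considerably longer.

Key step: step 2

Remarks on the chemistry: the (S,S) antipode of the ammonium salt is assumed to lead to (R)-8 (its mirror image would be used if the sense proved opposite), and 22 is assumed to be purchasable as the pure (E) isomer.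

## Route

Step 1
Reactants: 1 2,2-dimethylcyclohexanone; 2 di-tert-butyl dicarbonate
Product: 5 tert-butyl 3,3-dimethyl-2-oxocyclohexane-1-carboxylate, via ketone lithium enolate 3 (not isolated), via keto ester lithium enolate 4 (not isolated)
Conditions: LiN(i-Pr)2 (2.1 equiv), THF, −78 °C; then 2, −78 → 0 °C; AcOH
Reagents that add atoms: none
Why: Claisen-type C-acylation of a ketone enolate: C6 of 1 is the only enolisable position, and the second equivalent of base converts the acidic product at once into chelated enolate 4, which draws the acylation to carbon and stops proton exchange with 3.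

Step 2
Reactants: 5 tert-butyl 3,3-dimethyl-2-oxocyclohexane-1-carboxylate; 6 iodomethane
Product: 8 tert-butyl (R)-1,3,3-trimethyl-2-oxocyclohexane-1-carboxylate, via cesium enolate 7 (not isolated)
Conditions: 6 (3 equiv), CsOH·H2O (3 equiv), (S,S)-N-spiro bis(binaphthyl-2,2′-dimethylene)ammonium bromide with 3,5-(CF3)2C6H3 groups at C3 and C3′ (1–2 mol%), toluene, −40 °C
Reagents that add atoms: none
Why: Solid CsOH·H2O removes the doubly activated C10–H of 5 at the toluene interface to give cesium enolate 7; its cation is exchanged for the chiral ammonium ion, and the lipophilic ion pair attacks 6 through carbon in an SN2 step, forming the C10–CH3 bond. The closest known reaction type is the phase-transfer asymmetric alkylation of cyclic β-keto tert-butyl esters with C2-symmetric binaphthyl-derived ammonium salts. No ring is closed. The new quaternary centre C10 is controlled by the catalyst alone: the 3,3′-aryl groups of the ammonium ion wall off one face of the planar enolate, so 6 approaches from the open face, and the (S,S) salt is the one expected to give R. The step needs enantiofacial selectivity, C- over O-alkylation and a single site of reaction; the bulky tert-butyl ester makes the two enolate faces as different as possible inside the ion pair, the soft iodide favours carbon, and quaternary C4 leaves C10 as the only enolisable position. Because 8 has no α-hydrogen, it can neither be methylated again nor racemise under the basic conditions. Low temperature and the insolubility of the base in toluene keep the uncatalysed racemic pathway slow, which matters because 6 is small and reactive.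

Step 3
Reactants: 9 but-3-yn-2-one
Product: 10 2-ethynyl-2-methyl-1,3-dioxolane
Conditions: Me3SiOCH2CH2OSiMe3, Me3SiOTf (cat.), CH2Cl2, −78 → −20 °C; pyridine
Reagents that add atoms: 1,2-bis(trimethylsilyloxy)ethane, C[Si](C)(C)OCCO[Si](C)(C)C
Why: Silyl triflate-catalysed ketalisation with a bis-silylated diol: the aprotic, cold conditions should form the dioxolane without conjugate addition to the ynone, driven by formation of the siloxane.

Step 4
Reactants: 8 tert-butyl (R)-1,3,3-trimethyl-2-oxocyclohexane-1-carboxylate; 10 2-ethynyl-2-methyl-1,3-dioxolane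
Product: 13 tert-butyl (1R)-2-hydroxy-1,3,3-trimethyl-2-[(2-methyl-1,3-dioxolan-2-yl)ethynyl]cyclohexane-1-carboxylate (both C2 epimers), via lithium acetylide 11 (not isolated), via dichlorocerium acetylide 12 (not isolated)
Conditions: 10, n-BuLi, THF, −78 °C; CeCl3 (anhydrous), −78 °C; then 8, −78 → −40 °C; aq NH4Cl, −78 °C
Reagents that add atoms: none
Why: 1,2-Addition of an organocerium acetylide to a ketone: 8 has no α-hydrogen and cannot be enolised, the linear sp nucleophile is slim enough to reach the carbonyl carbon between C4 and C10, and the oxophilic, weakly basic trivalent cerium reagent activates the ketone while sparing the tert-butyl ester. The configuration of the new carbinol carbon C5 does not matter because C5 becomes sp2 in step 6; the cold quench guards against retro-aldol opening of the alkoxide.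

Step 5
Reactants: 13 tert-butyl (1R)-2-hydroxy-1,3,3-trimethyl-2-[(2-methyl-1,3-dioxolan-2-yl)ethynyl]cyclohexane-1-carboxylate
Product: 14 tert-butyl (1R)-2-hydroxy-1,3,3-trimethyl-2-[2-(2-methyl-1,3-dioxolan-2-yl)ethyl]cyclohexane-1-carboxylate (both C2 epimers)
Conditions: H2 (1 atm), Pd/C, Et3N (trace), EtOAc, rt
Reagents that add atoms: none
Why: Heterogeneous hydrogenation of the alkyne to the alkane; the trace of amine keeps the medium non-acidic, so neither hydrogenolysis of the tertiary propargylic C–O bond nor ketal exchange with the γ-hydroxyl should set in.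

Step 6
Reactants: 14 tert-butyl (1R)-2-hydroxy-1,3,3-trimethyl-2-[2-(2-methyl-1,3-dioxolan-2-yl)ethyl]cyclohexane-1-carboxylate
Product: 16 tert-butyl (1R)-1,3,3-trimethyl-2-[2-(2-methyl-1,3-dioxolan-2-yl)ethylidene]cyclohexane-1-carboxylate (alkene geometry not fixed), via chlorosulfite ester 15 (not isolated)
Conditions: SOCl2, pyridine, CH2Cl2, 0 °C → rt
Reagents that add atoms: none
Why: Dehydration of a tertiary alcohol through its chlorosulfite (E2 with pyridine as base): C4 and C10 are quaternary, so only C6 offers β-hydrogens and the exocyclic C5=C6 alkene is the only possible olefin, while the basic medium spares ketal and tert-butyl ester. The alkene geometry is irrelevant, since both isomers lead to the same C5 centre in step 8.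

Step 7
Reactants: 16 tert-butyl (1R)-1,3,3-trimethyl-2-[2-(2-methyl-1,3-dioxolan-2-yl)ethylidene]cyclohexane-1-carboxylate
Product: 17 [(1R)-1,3,3-trimethyl-2-[2-(2-methyl-1,3-dioxolan-2-yl)ethylidene]cyclohexyl]methanol
Conditions: LiAlH4, THF, 0 °C → reflux; then H2O, aq NaOH
Reagents that add atoms: none
Why: Hydride reduction of an ester to the primary alcohol; ketal and isolated alkene are inert to LiAlH4, and the hindered tert-butyl ester is expected to need heating.

Step 8
Reactants: 17 [(1R)-1,3,3-trimethyl-2-[2-(2-methyl-1,3-dioxolan-2-yl)ethylidene]cyclohexyl]methanol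
Product: 18 [(1R,2R)-1,3,3-trimethyl-2-[2-(2-methyl-1,3-dioxolan-2-yl)ethyl]cyclohexyl]methanol
Conditions: H2 (1–50 bar), [Ir(cod)(PCy3)(py)]PF6 (10 mol%), CH2Cl2, rt
Reagents that add atoms: none
Why: Hydroxyl-directed homogeneous hydrogenation with a cationic monovalent iridium complex: the C9 hydroxyl and the C5=C6 alkene bind the same metal centre, so both hydrogens are delivered to the alkene face on the side of the CH2OH group. C5–H should therefore end cis to C9 and the chain trans to C9 (cis to the C10 methyl), which is 5R relative to the fixed 10R centre, whatever the alkene geometry.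

Step 9
Reactants: 18 [(1R,2R)-1,3,3-trimethyl-2-[2-(2-methyl-1,3-dioxolan-2-yl)ethyl]cyclohexyl]methanol
Product: 19 (1R,2R)-1,3,3-trimethyl-2-[2-(2-methyl-1,3-dioxolan-2-yl)ethyl]cyclohexane-1-carbaldehyde
Conditions: Dess–Martin periodinane, pyridine, CH2Cl2, 0 °C → rt
Reagents that add atoms: none
Why: Dess–Martin oxidation of a neopentyl primary alcohol; the aldehyde has no α-hydrogen (C10 is quaternary), so it can neither epimerise nor self-condense, and pyridine buffers the acetic acid for the ketal.

Step 10
Reactants: 19 (1R,2R)-1,3,3-trimethyl-2-[2-(2-methyl-1,3-dioxolan-2-yl)ethyl]cyclohexane-1-carbaldehyde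
Product: 20 1-[(1R,2R)-1,3,3-trimethyl-2-[2-(2-methyl-1,3-dioxolan-2-yl)ethyl]cyclohexyl]ethan-1-ol (both carbinol epimers)
Conditions: MeMgBr, THF, −78 → 0 °C; aq NH4Cl
Reagents that add atoms: methylmagnesium bromide, C[Mg]Br
Why: Grignard addition to an aldehyde forms the C9–C11 bond; the new carbinol centre is not controlled and is removed in step 11.

Step 11
Reactants: 20 1-[(1R,2R)-1,3,3-trimethyl-2-[2-(2-methyl-1,3-dioxolan-2-yl)ethyl]cyclohexyl]ethan-1-ol
Product: 21 1-[(1R,2R)-1,3,3-trimethyl-2-[2-(2-methyl-1,3-dioxolan-2-yl)ethyl]cyclohexyl]ethan-1-one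
Conditions: Dess–Martin periodinane, pyridine, CH2Cl2, 0 °C → rt
Reagents that add atoms: none
Why: Dess–Martin oxidation of the secondary alcohol converges both epimers on the methyl ketone; C10 is quaternary and C5 is remote from the carbonyl, so no stereocentre is at risk.

Step 12
Reactants: 21 1-[(1R,2R)-1,3,3-trimethyl-2-[2-(2-methyl-1,3-dioxolan-2-yl)ethyl]cyclohexyl]ethan-1-one; 22 (E)-4-bromo-3-methylbut-2-en-1-yl acetate
Product: 24 (2E)-3-methyl-6-oxo-6-[(1R,2R)-1,3,3-trimethyl-2-[2-(2-methyl-1,3-dioxolan-2-yl)ethyl]cyclohexyl]hex-2-en-1-yl acetate, via methyl ketone lithium enolate 23 (not isolated)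
Conditions: LiN(i-Pr)2 (1.0 equiv), THF, −78 °C; then 22, DMPU, −78 → −30 °C
Reagents that add atoms: none
Why: SN2 alkylation of a lithium enolate with an allylic bromide: C11 is the only enolisable position of 21 because C10 is quaternary, so the enolate forms regiospecifically, and the primary allylic bromide should react at low temperature faster than the acetate is attacked. The (E) geometry arrives with 22 and is not touched.

Step 13
Reactants: 24 (2E)-3-methyl-6-oxo-6-[(1R,2R)-1,3,3-trimethyl-2-[2-(2-methyl-1,3-dioxolan-2-yl)ethyl]cyclohexyl]hex-2-en-1-yl acetate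
Product: 25 (2E)-3-methyl-6-oxo-6-[(1R,2R)-1,3,3-trimethyl-2-(3-oxobutyl)cyclohexyl]hex-2-en-1-yl acetate
Conditions: 1 M aq HCl, THF, 0 °C → rt
Reagents that add atoms: water, O
Why: Acid-catalysed hydrolysis of the dioxolane; dilute acid at room temperature should leave the primary allylic acetate and the hindered C9 ketone alone, and neither stereocentre is enolisable.

## Compound list

1 | 2,2-dimethylcyclohexanone | CC1(C)CCCCC1=O | starting material
2 | di-tert-butyl dicarbonate | CC(C)(C)OC(=O)OC(=O)OC(C)(C)C | starting material
3 | lithium 6,6-dimethylcyclohex-1-en-1-olate (enolate of 1, not isolated) | [Li+].[O-]C1=CCCCC1(C)C | intermediate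
4 | lithium 2-(tert-butoxycarbonyl)-6,6-dimethylcyclohex-1-en-1-olate (enolate of 5, not isolated) | [Li+].[O-]C1=C(C(=O)OC(C)(C)C)CCCC1(C)C | intermediate
5 | tert-butyl 3,3-dimethyl-2-oxocyclohexane-1-carboxylate (racemic, C1 labile) | CC1(C)CCCC(C(=O)OC(C)(C)C)C1=O | intermediate
6 | iodomethane | CI | starting material
7 | cesium 2-(tert-butoxycarbonyl)-6,6-dimethylcyclohex-1-en-1-olate (not isolated) | [Cs+].[O-]C1=C(C(=O)OC(C)(C)C)CCCC1(C)C | intermediate
8 | tert-butyl (R)-1,3,3-trimethyl-2-oxocyclohexane-1-carboxylate | CC(C)(C)OC(=O)[C@]1(C)CCCC(C)(C)C1=O | intermediate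
9 | but-3-yn-2-one | CC(=O)C#C | starting material
10 | 2-ethynyl-2-methyl-1,3-dioxolane | C#CC1(C)OCCO1 | intermediate
11 | lithium acetylide of 10 (not isolated) | [Li]C#CC1(C)OCCO1 | intermediate
12 | dichlorocerium acetylide of 10 (not isolated) | Cl[Ce](Cl)C#CC1(C)OCCO1 | intermediate
13 | tert-butyl (1R)-2-hydroxy-1,3,3-trimethyl-2-[(2-methyl-1,3-dioxolan-2-yl)ethynyl]cyclohexane-1-carboxylate (C2 epimers) | OC1(C#CC2(C)OCCO2)C(C)(C)CCC[C@@]1(C)C(=O)OC(C)(C)C | intermediate
14 | tert-butyl (1R)-2-hydroxy-1,3,3-trimethyl-2-[2-(2-methyl-1,3-dioxolan-2-yl)ethyl]cyclohexane-1-carboxylate (C2 epimers) | OC1(CCC2(C)OCCO2)C(C)(C)CCC[C@@]1(C)C(=O)OC(C)(C)C | intermediate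
15 | chlorosulfite ester of 14 (not isolated) | O=S(Cl)OC1(CCC2(C)OCCO2)C(C)(C)CCC[C@@]1(C)C(=O)OC(C)(C)C | intermediate
16 | tert-butyl (1R)-1,3,3-trimethyl-2-[2-(2-methyl-1,3-dioxolan-2-yl)ethylidene]cyclohexane-1-carboxylate (E/Z not fixed) | CC1(OCCO1)CC=C1C(C)(C)CCC[C@@]1(C)C(=O)OC(C)(C)C | intermediate
17 | [(1R)-1,3,3-trimethyl-2-[2-(2-methyl-1,3-dioxolan-2-yl)ethylidene]cyclohexyl]methanol | CC1(OCCO1)CC=C1C(C)(C)CCC[C@@]1(C)CO | intermediate
18 | [(1R,2R)-1,3,3-trimethyl-2-[2-(2-methyl-1,3-dioxolan-2-yl)ethyl]cyclohexyl]methanol | CC1(OCCO1)CC[C@@H]1C(C)(C)CCC[C@@]1(C)CO | intermediate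
19 | (1R,2R)-1,3,3-trimethyl-2-[2-(2-methyl-1,3-dioxolan-2-yl)ethyl]cyclohexane-1-carbaldehyde | CC1(OCCO1)CC[C@@H]1C(C)(C)CCC[C@@]1(C)C=O | intermediate
20 | 1-[(1R,2R)-1,3,3-trimethyl-2-[2-(2-methyl-1,3-dioxolan-2-yl)ethyl]cyclohexyl]ethan-1-ol (carbinol epimers) | CC1(OCCO1)CC[C@@H]1C(C)(C)CCC[C@@]1(C)C(C)O | intermediate
21 | 1-[(1R,2R)-1,3,3-trimethyl-2-[2-(2-methyl-1,3-dioxolan-2-yl)ethyl]cyclohexyl]ethan-1-one | CC1(OCCO1)CC[C@@H]1C(C)(C)CCC[C@@]1(C)C(C)=O | intermediate
22 | (E)-4-bromo-3-methylbut-2-en-1-yl acetate | BrC/C(C)=C/COC(C)=O | starting material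
23 | lithium enolate of 21 at C11 (not isolated) | CC1(OCCO1)CC[C@@H]1C(C)(C)CCC[C@@]1(C)C(=C)[O-].[Li+] | intermediate
24 | (2E)-3-methyl-6-oxo-6-[(1R,2R)-1,3,3-trimethyl-2-[2-(2-methyl-1,3-dioxolan-2-yl)ethyl]cyclohexyl]hex-2-en-1-yl acetate | CC1(OCCO1)CC[C@@H]1C(C)(C)CCC[C@@]1(C)C(=O)CC/C(C)=C/COC(C)=O | intermediate
25 | (2E)-3-methyl-6-oxo-6-[(1R,2R)-1,3,3-trimethyl-2-(3-oxobutyl)cyclohexyl]hex-2-en-1-yl acetate | CC(=O)CC[C@@H]1C(C)(C)CCC[C@@]1(C)C(=O)CC/C(C)=C/COC(C)=O | target

## Step count and least certain steps

Total step count: 13. Longest linear sequence: 12 steps (1 to 25 through steps 1, 2 and 4–13); step 3 is a one-step side branch that prepares 10.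

Step 2 (key step). The most likely failure is insufficient facial discrimination in the ion pair. The electrophile is the smallest possible one, the gem-dimethyl group beside the enolate oxygen may distort the usual catalyst–enolate geometry, and uncatalysed interfacial methylation would add racemic material. The fallback replaces asymmetric induction by resolution. It sets out from 5, which is methylated without chiral catalyst (K2CO3, 6, acetone) to racemic tert-butyl 1,3,3-trimethyl-2-oxocyclohexane-1-carboxylate F1. Preparative chromatography on a chiral stationary phase (amylose tris(3,5-dimethylphenylcarbamate), supercritical CO2–2-propanol) would separate F1 into 8 and its mirror image, tert-butyl (S)-1,3,3-trimethyl-2-oxocyclohexane-1-carboxylate F2. The route is re-entered at 8.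

Step 4. The carbonyl carbon sits between two quaternary centres, so addition may be slow. Retro-aldol cleavage of the C5–C10 bond of the tertiary alkoxide (expelling the ester enolate) or attack on the ester could then compete. The fallback carries C9 at the alcohol oxidation level, which removes both pathways. It sets out from 8 and returns at 17.
- LiAlH4 reduces ketone and ester to the diol (2S)-2-(hydroxymethyl)-2,6,6-trimethylcyclohexan-1-ol F3.
- TBSCl–imidazole silylates only the primary hydroxyl to give silyl ether F4.
- Dess–Martin oxidation returns the ring carbonyl, giving (2S)-2-[(tert-butyldimethylsilyloxy)methyl]-2,6,6-trimethylcyclohexan-1-one F5.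
- Addition of 12 gives propargylic alcohol F6.
- Hydrogenation (H2, Pd/C) gives the saturated carbinol F7.
- SOCl2–pyridine gives the silyl ether F8 of 17, and Bu4NF then releases 17.

Step 6. Ionisation of the chlorosulfite may outrun the E2 elimination and be followed by a Wagner–Meerwein methyl shift from C4 or by chloride capture. The alkene also suffers 1,3-allylic strain against a quaternary neighbour, which slows its formation. The fallback is a reductive elimination at the alkyne stage, with no cation at C5. It sets out from 13 and returns at 18.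
- The magnesium alkoxide of 13 (EtMgCl) is treated with Cp2Zr(H)Cl; hydrozirconation of the alkyne and syn β-elimination of the alkoxide would give the allene tert-butyl (1R)-1,3,3-trimethyl-2-[2-(2-methyl-1,3-dioxolan-2-yl)ethenylidene]cyclohexane-1-carboxylate F9.
- LiAlH4 gives the allenyl carbinol F10.
- Hydroxyl-directed hydrogenation with [Ir(cod)(PCy3)(py)]PF6 saturates both allene double bonds and gives 18.

Step 8. Facial selectivity may be poor or conversion may stall. The alkene is trisubstituted and lies between two quaternary carbons, the methyl and hydroxymethyl groups on C10 differ little in size, the ketal oxygens can compete for the metal, and the iridium catalyst deactivates when the substrate reacts slowly. The fallback uses reagent control in place of substrate direction. It sets out from 17 and returns at 18.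
- Ac2O–pyridine gives the acetate [(1R)-1,3,3-trimethyl-2-[2-(2-methyl-1,3-dioxolan-2-yl)ethylidene]cyclohexyl]methyl acetate F11.
- F11 is hydrogenated with a chiral iridium N,P-ligand catalyst, [Ir(cod)(L*)][B(3,5-(CF3)2C6H3)4] with L* a phosphinooxazoline or pyridyl phosphinite (the antipode that adds hydrogen cis to C9), H2 (50 bar), CH2Cl2. This would give the saturated acetate F12.
- K2CO3 in MeOH gives 18.

Step 12. Acyl transfer from the allylic acetate of 22 to enolate 23, or proton exchange between 23 and product 24 leading to double alkylation, may erode the alkylation. The fallback uses a stabilised carbanion in place of the ketone enolate. It sets out from 19 and returns at 24.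
- LiCH2SO2Ph adds to 19 to give the β-hydroxy sulfone F13.
- Dess–Martin oxidation gives the β-keto sulfone 2-(phenylsulfonyl)-1-[(1R,2R)-1,3,3-trimethyl-2-[2-(2-methyl-1,3-dioxolan-2-yl)ethyl]cyclohexyl]ethan-1-one F14.
- K2CO3 and 22 in DMF alkylate the doubly activated carbon under conditions that leave the acetate alone, giving the alkylated keto sulfone F15.
- Reductive desulfonylation with SmI2 (THF–MeOH, −78 °C) gives 24.

## Further compounds

F1 | step 2 | racemic tert-butyl 1,3,3-trimethyl-2-oxocyclohexane-1-carboxylate | CC(C)(C)OC(=O)C1(C)CCCC(C)(C)C1=O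
F2 | step 2 | tert-butyl (S)-1,3,3-trimethyl-2-oxocyclohexane-1-carboxylate | CC(C)(C)OC(=O)[C@@]1(C)CCCC(C)(C)C1=O
F3 | step 4 | (2S)-2-(hydroxymethyl)-2,6,6-trimethylcyclohexan-1-ol (C1 epimers) | OC1C(C)(C)CCC[C@@]1(C)CO
F4 | step 4 | (2S)-2-[(tert-butyldimethylsilyloxy)methyl]-2,6,6-trimethylcyclohexan-1-ol (C1 epimers) | OC1C(C)(C)CCC[C@@]1(C)CO[Si](C)(C)C(C)(C)C
F5 | step 4 | (2S)-2-[(tert-butyldimethylsilyloxy)methyl]-2,6,6-trimethylcyclohexan-1-one | O=C1C(C)(C)CCC[C@@]1(C)CO[Si](C)(C)C(C)(C)C
F6 | step 4 | (2S)-2-[(tert-butyldimethylsilyloxy)methyl]-2,6,6-trimethyl-1-[(2-methyl-1,3-dioxolan-2-yl)ethynyl]cyclohexan-1-ol (C1 epimers) | OC1(C#CC2(C)OCCO2)C(C)(C)CCC[C@@]1(C)CO[Si](C)(C)C(C)(C)C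
F7 | step 4 | (2S)-2-[(tert-butyldimethylsilyloxy)methyl]-2,6,6-trimethyl-1-[2-(2-methyl-1,3-dioxolan-2-yl)ethyl]cyclohexan-1-ol (C1 epimers) | OC1(CCC2(C)OCCO2)C(C)(C)CCC[C@@]1(C)CO[Si](C)(C)C(C)(C)C
F8 | step 4 | tert-butyldimethylsilyl ether of 17 | CC1(OCCO1)CC=C1C(C)(C)CCC[C@@]1(C)CO[Si](C)(C)C(C)(C)C
F9 | step 6 | tert-butyl (1R)-1,3,3-trimethyl-2-[2-(2-methyl-1,3-dioxolan-2-yl)ethenylidene]cyclohexane-1-carboxylate | CC1(OCCO1)C=C=C1C(C)(C)CCC[C@@]1(C)C(=O)OC(C)(C)C
F10 | step 6 | [(1R)-1,3,3-trimethyl-2-[2-(2-methyl-1,3-dioxolan-2-yl)ethenylidene]cyclohexyl]methanol | CC1(OCCO1)C=C=C1C(C)(C)CCC[C@@]1(C)CO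
F11 | step 8 | [(1R)-1,3,3-trimethyl-2-[2-(2-methyl-1,3-dioxolan-2-yl)ethylidene]cyclohexyl]methyl acetate | CC1(OCCO1)CC=C1C(C)(C)CCC[C@@]1(C)COC(C)=O
F12 | step 8 | [(1R,2R)-1,3,3-trimethyl-2-[2-(2-methyl-1,3-dioxolan-2-yl)ethyl]cyclohexyl]methyl acetate | CC1(OCCO1)CC[C@@H]1C(C)(C)CCC[C@@]1(C)COC(C)=O
F13 | step 12 | 2-(phenylsulfonyl)-1-[(1R,2R)-1,3,3-trimethyl-2-[2-(2-methyl-1,3-dioxolan-2-yl)ethyl]cyclohexyl]ethan-1-ol (carbinol epimers) | CC1(OCCO1)CC[C@@H]1C(C)(C)CCC[C@@]1(C)C(O)CS(=O)(=O)c1ccccc1
F14 | step 12 | 2-(phenylsulfonyl)-1-[(1R,2R)-1,3,3-trimethyl-2-[2-(2-methyl-1,3-dioxolan-2-yl)ethyl]cyclohexyl]ethan-1-one | CC1(OCCO1)CC[C@@H]1C(C)(C)CCC[C@@]1(C)C(=O)CS(=O)(=O)c1ccccc1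
F15 | step 12 | (2E)-3-methyl-6-oxo-5-(phenylsulfonyl)-6-[(1R,2R)-1,3,3-trimethyl-2-[2-(2-methyl-1,3-dioxolan-2-yl)ethyl]cyclohexyl]hex-2-en-1-yl acetate (epimers at the sulfonyl carbon) | CC1(OCCO1)CC[C@@H]1C(C)(C)CCC[C@@]1(C)C(=O)C(C/C(C)=C/COC(C)=O)S(=O)(=O)c1ccccc1
A1 | alternative 1 | [(1R,6R)-1,5,5-trimethyl-6-[2-(2-methyl-1,3-dioxolan-2-yl)ethyl]cyclohex-2-en-1-yl]methanol | CC1(OCCO1)CC[C@@H]2C(C)(C)CC=C[C@@]2(C)CO
A2 | alternative 1 | tributyl({[(1R,4R)-3,5,5-trimethyl-4-[2-(2-methyl-1,3-dioxolan-2-yl)ethyl]cyclohex-2-en-1-yl]oxy}methyl)stannane | CC1(OCCO1)CC[C@@H]2C(C)(C)C[C@@H](OC[Sn](CCCC)(CCCC)CCCC)C=C2C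
A3 | alternative 2 | (2E)-6-hydroxy-3-methyl-6-[(1R,2R)-1,3,3-trimethyl-2-[2-(2-methyl-1,3-dioxolan-2-yl)ethyl]-6-oxocyclohexyl]hex-2-en-1-yl acetate (carbinol epimers) | CC1(OCCO1)CC[C@@H]2C(C)(C)CCC(=O)[C@@]2(C)C(O)CC/C(C)=C/COC(C)=O
A4 | alternative 2 | 2,4,4-trimethylcyclohex-2-en-1-one | CC1=CC(C)(C)CCC1=O
A5 | alternative 2 | [2-(2-methyl-1,3-dioxolan-2-yl)ethyl]magnesium bromide | CC1(CC[Mg]Br)OCCO1
A6 | alternative 2 | (2E)-3-methyl-6-oxohex-2-en-1-yl acetate | CC(=O)OC/C=C(C)/CCC=O
A7 | alternative 3 | (1R,2R)-2-[(tert-butyldimethylsilyloxy)methyl]-2,6,6-trimethylcyclohex-3-ene-1-carboxylic acid | OC(=O)[C@@H]1C(C)(C)CC=C[C@@]1(C)CO[Si](C)(C)C(C)(C)C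
A8 | alternative 3 | (6S)-6-[(1Z)-3-(tert-butyldimethylsilyloxy)-2-methylprop-1-en-1-yl]-4,4-dimethyloxan-2-one | O=C1CC(C)(C)C[C@H](O1)/C=C(\CO[Si](C)(C)C(C)(C)C)C
A9 | alternative 3 | tert-butyldimethylsilyl ketene acetal of A8 | CC(C)(C)[Si](C)(C)OC1=CC(C)(C)C[C@H](O1)/C=C(\CO[Si](C)(C)C(C)(C)C)C
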